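Readings and results are simulated for an exercise.

Side product creeps on slowly after target has stood still: in the winter run target reads 74.1 % at 4.00 min and 75.0 % at 10.0 min, while side product climbs from 10.6 % to 15.5 %. These end values lie close to the winter charges of reagent and transfer agent, 75.0 % and 15.0 % of the starting material charged.

| setting | winter | red | amber | teal |
|---|---|---|---|---|
| starting material | 0.020 M | 0.020 M | 0.020 M | 0.020 M |
| reagent | 0.015 M | 0.0150 M | 0.0300 M | 0.0600 M |
| transfer agent | 3 mM | 2.00 mM | 2.00 mM | 2.00 mM |
| initiator | 2 mM | 2.0 mM | 2.0 mM | 2.0 mM |
| remark | run made earlier |  |  |  |
| time |  | 30 min | 30 min | 30 min |

winter run (percent of the starting material charged)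

| time / min | target / % | side product / % |
|---|---|---|
| 2.00 | 63.4 | 6.0 |
| 4.00 | 74.1 | 10.6 |
| 6.00 | 74.1 | 12.8 |
| 8.00 | 75.6 | 14.7 |
| 10.0 | 75.0 | 15.5 |

(each reading ± 0.5 percentage points)

- percent here means starting material units held: one ended chains B counts as two
- on the list of suspects stand: 2 second chain carrier -> ended chains A; transfer agent + first chain carrier -> side product + idle radical; reagent + first chain carrier -> target + second chain carrier; starting material + initiating radical -> capped initiator + first chain carrier; initiator -> 2 initiating radical; starting material + second chain carrier -> by-product + first chain carrier; 2 first chain carrier -> ended chains B; 2 idle radical -> ended radicals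
- "hardly changes" means that all values lie within two and a half points (for a concentration: within two and a half percent of the largest)
- no earlier run changes the charge of transfer agent; that part of a forecast is a guess

1. share of target in all that became target or side product for red, amber, teal, in this order
2. the shape of the row from first to last (hardly changes / rises, then falls / rises all the way / falls, then rises / falls all the way)

The first chain carrier is shared between reagent and transfer agent, so one number is worth carrying. In the winter run at 2.00 min, the natural log of the fraction of reagent left over that of the fraction of transfer agent left reads 3.65. This is S, the selectivity factor: how many times faster the first chain carrier takes reagent than transfer agent at equal concentrations.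

Two chemists disagree about the new flasks. One counts charges: as in the winter run, reagent and transfer agent both end at their charges, so the share is reagent charge over the sum, 88.2 %, 93.8 % and 96.8 % for red, amber and teal.

The other counts competition. Each chain turn uses one starting material, and each initiating radical can take one more, two for each initiator. So the crossing lies near the reagent charge that equals the starting material charge less twice the initiator charge, 16.0 mM. Red stands just below it, with 0.0150 M of reagent, so the charges still count there. Amber stands above it, with 0.0300 M, so starting material becomes the limiting reagent and S divides what passes.

The forecast takes this second side: 88.2 %, 97.5 %, 99 %, rises all the way, because “starting material becomes limiting”. Both views rise, but in amber they part, the forecast standing higher than the charge count. The winter run held 3 mM of transfer agent and these flasks hold 2.00 mM; the amber and teal points of the forecast would be wrong if a run at that charge showed a factor clearly apart from the reading 3.65, which itself carries the scatter of the readings.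

The simulation gives 88.2 %, 97.5 % and 98.9 %, rises all the way, so competition holds for amber and teal, while the charge count keeps red, where it gave the same 88.2 %. Amber ends with 0 % of its starting material left, but 35 % of its reagent and 75 % of its transfer agent. Raising the reagent fraction left to the power one over S gives the transfer agent fraction left: amber's reagent gives 75.0 %, and teal's 67 % gives 89.6 %, where teal holds 89 %.

    2 second chain carrier → ended chains A (k = 3.00 × 10⁸ /M/s)
    transfer agent + first chain carrier → side product + idle radical (kL = 1.60 × 10⁵ /M/s)
    reagent + first chain carrier → target + second chain carrier (k = 5.70 × 10⁵ /M/s)
    starting material + initiating radical → capped initiator + first chain carrier (k = 5.10 × 10⁵ /M/s)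
    initiator → 2 initiating radical (k = 0.00310 /s)
    starting material + second chain carrier → by-product + first chain carrier (k = 7.10 × 10⁵ /M/s)
    2 first chain carrier → ended chains B (k = 5.60 × 10⁷ /M/s)
    2 idle radical → ended radicals (k = 1.00 × 10⁸ /M/s)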